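Remark: positions follow the benzo[7]annulene numbering of ring B (C5 spiro, C6H2, C7, C8, C9, arene carbons C4a and C9a); the atom mapping was checked: the carbonyl carbon of the indanone becomes C9, its methylene C6 and its diester carbon C5, so the 5,6,7-trimethoxy pattern of the indanone falls on C2–C4 of the target.
Remark: the enantiomer of the phosphinooxazoline ligand of step 6 that directs hydrogen to the Si face of C7 is fixed in a first screen.
Remark: benzyl bromoacetate and 1,3-dimethoxypropan-2-one are taken as purchasable.

## Structural features

The target is a spiro-fused tricycle: ring A is a 2,3,4-trimethoxybenzene (C1–C4, C4a, C9a), fused through C4a and C9a to the seven-membered carbocycle ring B (C5–C9). C5 is the spiro atom that ring B shares with ring C, a 3',5'-dimethoxycyclohexa-2',5'-dien-4'-one. Ring C is symmetric about the C5–C4' axis, so C5 is quaternary but not stereogenic. The stereochemical problem is the contiguous triad C7 (R, methyl), C8 (S, methyl) and C9 (R, acetoxy): the two methyl groups are trans, and the acetoxy group is trans to the C8 methyl group. The fragile parts are the cross-conjugated dienone, which acid rearranges to a phenol and nucleophiles attack, and the C9 acetate, which is benzylic to an electron-rich ring and ionises or hydrolyses easily. The difficulty is twofold: a quaternary carbon must be built beside the methoxy-bearing C4 inside a seven-membered ring, and C7 carries a hydrogen that cannot be epimerised, so its configuration must come from a chiral reagent, whereas C8 can be corrected by enolisation while C9 is a ketone. The key step exploits the fact that the adjacent methyl-bearing carbons C7 and C8 stand between C9 (carbonyl level) and the methylene C6. This is a 2-butyne unit set into the C(=O)–CH2 bond of a 1-indanone, whose remaining sp3 carbon is the future C5 and carries two ester carbons, the two CH= carbons that ring C needs.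

## Logic of the disconnections

22 to 21 to 20. The acyl C–O bond at C9 is cut first, then the O–Si bond. The acetate tolerates neither hydride nor base, so it goes on last, and a silyl ether carries the C9 oxygen through the construction of ring C. The last two steps are then protecting-group operations on a finished skeleton. The demand is that the silyl ether of 20 comes off without acid and without strong base.

20 to 17 and 18. Both C=C bonds of ring C (C2'=C3' and C5'=C6') are cut. Ring C is symmetric, so it divides into the three-carbon ketone 18 and two formyl groups on C5. The spiro carbon is already quaternary in 17 and poses no stereochemical question. The demand is a twofold aldol condensation in one flask that outruns loss of a formyl group from 17.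

17 to 16 to 15 to 14. No skeletal bond is cut: the formyl groups are traced to the primary alcohols of 16, these to the two methyl esters of 15, and the silyl ether of 15 to the carbinol of 14. A geminal diester is the sturdiest form in which two one-carbon arms at C5 can pass through metal catalysis and ketone chemistry. The demand is that C9–OH is masked before the hydride reduction and the oxidation.

14 to 13. The C9–H bond is cut. With C9 as an aryl ketone the oxygen is present from the start and the configuration can be set by a chiral reducing agent. The gain is one stereocentre fewer and a C8 centre that is correctable. The demand is hydride delivery to the Si face of C9 without epimerising C8.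

13 to 11. The C7–H and C8–H bonds are cut. All stereocentres vanish, since 11 is achiral. Only C7 has to be set by the catalyst, because C8 is equilibrated afterwards through the enolate. The demand is face-selective addition of hydrogen to a tetrasubstituted alkene; a CuH–phosphine catalyst is avoided because it would reduce the aryl ketone instead.

11 to 7 and 8. The bonds C9–C8 and C7–C6 are cut. C7, C8 and their methyl groups are the four carbons of 8, and what remains is a five-membered aryl ketone. Ring B shrinks to an indanone and, 8 being symmetric, no regiochemistry arises. The demand is a catalyst that opens the C(=O)–CH2 bond of 7 and not the C(=O)–aryl bond, next to a quaternary carbon and two esters.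

7 to 6 to 5. The aryl–C(=O) bond is cut, then the benzyl O–C bond of the ester. Only one arene position can reach the acyl carbon, and it is para to a methoxy group. The demand is ring closure without demethylation and without intermolecular acylation; the acid is released by hydrogenolysis, so no carbocation meets the electron-rich ring.

5 to 3 and 4. The bond between the quaternary carbon and its CH2 group is cut. This leaves a stabilised tertiary carbanion and a primary α-halo ester, the best pairing for making a quaternary centre. The demand is a clean SN2 alkylation.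

3 to 1 and 2. The aryl–C bond is cut. Both fragments are purchasable, and the methoxy pattern of 1 places the future C4 methoxy group next to the future C5. The demand is a cross-coupling that tolerates an ortho methoxy group.

## Other disconnections considered

Alternative 1: The cut is made in ring C at C5–C6' and C2'=C3'. Ring B is complete and C5 carries one formyl group and one hydrogen, as in aldehyde A2 (methyl groups trans as in the target).
- Forward step: DBU would form the enolate of A2, which adds to the β-carbon of the methoxy enone A3 (1,3,4-trimethoxybut-3-en-2-one) with loss of methanol. The methoxymethylene group of the ketone then condenses with the formyl carbon and closes ring C, giving the 9-deacetoxy compound A1.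
- In favour: ring C appears in one operation at the dienone oxidation level, and no 1,3-dialdehyde is involved.
- Against: A1 has a methylene at C9, so the acetoxy group would need a late benzylic C–H oxidation beside a dienone, with control of configuration. The quaternary centre is made by conjugate addition of a hindered, fully substituted enolate next to the C4 methoxy group. A3 must be prepared.
- Comparison, structure: both plans build ring C onto a finished ring B and leave C5 without a stereochemical question (equal).
- Comparison, mechanism: the addition–elimination and aldol sequence avoids the deformylation-prone dialdehyde and is on that point better than the twofold aldol chosen here. The chosen plan, however, carries the C9 oxygen from its first ketone and needs no C–H oxidation.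
- Comparison, step economy: the ring C operations are equal in number; the C9 oxidation and a separate asymmetric entry to A2 would make the whole longer.

Alternative 2: The cut is the C5–C6 bond of ring B. The precursor is the biaryl phenol A5, in which ring C is still a 2,6-dimethoxyphenol joined to ring A and the C9–C8–C7–C6 chain ends in a primary iodide.
- Forward step: the potassium phenolate of A5 (KOtBu, tBuOH–THF, high dilution) would attack the iodide through its para carbon. This closes ring B, creates the spiro carbon and dearomatises the phenol in one step, giving the silyl ether A4.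
- In favour: the three stereocentres are set in an open chain by dependable acyclic methods, which is better than the chosen plan, where C7 is set on a tetrasubstituted cyclic alkene. Ring C comes from an intact aromatic ring and need not be built (better). A4 is the same compound as 20, so the endgame is equal.
- Against: a seven-membered ring and a quaternary centre are formed together by C-alkylation of an ambident phenolate, in competition with intermolecular O-alkylation and base-induced elimination at the β-branched iodide. The biaryl bond of A5 has two ortho substituents on the ring A side, and A5 is a long linear target.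
- Comparison, structure: the alternative is the more convergent.
- Comparison, mechanism: the chosen insertion closes ring B at a metal centre and has no ambident competitor.
- Comparison, step economy: the chosen plan reaches 20 in eleven steps from 1, which a stereocontrolled synthesis of A5 plus a hindered cross-coupling is unlikely to beat.

Alternative 3: The cut removes both aryl–carbon bonds of ring B, C9–C9a and C5–C4a. Ring A would arrive as the aryne A8, made in the flask from the silyl triflate A7, and the rest as the cyclopentanone keto ester A9, which already carries the two trans methyl groups.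
- Forward step: CsF would release A8 and the enolate of A9 adds to it. The aryl anion then attacks the ketone and the four-membered alkoxide opens, so the arene is inserted into the C(=O)–CH(ester) bond and the five-membered ring becomes the benzo-fused seven-membered ring of A6.
- In favour: the step is convergent and mild. Like the chosen key step it is a two-atom ring expansion of a five-membered ketone (equal in concept). C7 and C8 are fixed beforehand in a small ring, which is better than reducing a tetrasubstituted alkene.
- Against: the methoxy group next to the aryne directs the enolate carbon to the distal aryne carbon. A6 therefore has its ketone at C5, where the target needs the quaternary spiro carbon, and its ester carbon at C9, where the target needs oxygen. The repair asks for an oxidative decarboxylation at C9 with stereocontrol and for homologation plus annulation at C5. A7 and enantiopure A9 each need several steps.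
- Comparison, structure: the chosen indanone places the carbonyl at C9 and both ring C carbons at C5 from the outset.
- Comparison, mechanism: each step hinges on one selectivity (which aryne carbon is attacked there, which C–C bond is cleaved here).
- Comparison, step economy: the alternative is shorter up to ring B but clearly longer after it.

Key step: step 5

## Route

Step 1
Reactants: 1 1-bromo-2,3,4-trimethoxybenzene; 2 dimethyl malonate
Product: 3 dimethyl 2-(2,3,4-trimethoxyphenyl)malonate
Conditions: Pd(OAc)2 (2 mol%), tBu3P·HBF4 (4 mol%), K3PO4, toluene, 90 °C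
Reagents that add atoms: none
Why: Pd-catalysed α-arylation of a malonate: oxidative addition of 1 to zerovalent palladium, exchange of bromide for the potassium enolate of 2 and C–C reductive elimination from divalent palladium. The bulky, electron-rich tBu3P tolerates the ortho methoxy group, and the product, being deprotonated by the base, is not arylated a second time.

Step 2
Reactants: 3 dimethyl 2-(2,3,4-trimethoxyphenyl)malonate; 4 benzyl bromoacetate
Product: 5 2-benzyl 1,1-dimethyl 1-(2,3,4-trimethoxyphenyl)ethane-1,1,2-tricarboxylate
Conditions: NaH, THF/DMF, 0 → 23 °C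
Reagents that add atoms: none
Why: SN2 alkylation of the sodium enolate of 3 with a primary α-bromo ester creates the quaternary carbon that becomes C5. The third carboxyl group is carried as a benzyl ester so that it can be freed later without acid or base.

Step 3
Reactants: 5 2-benzyl 1,1-dimethyl 1-(2,3,4-trimethoxyphenyl)ethane-1,1,2-tricarboxylate
Product: 6 3,3-bis(methoxycarbonyl)-3-(2,3,4-trimethoxyphenyl)propanoic acid
Conditions: H2 (1 atm), 10% Pd/C, EtOAc, 23 °C
Reagents that add atoms: none
Why: Hydrogenolysis of the benzyl ester on palladium; methyl esters and aryl methyl ethers are inert. Unlike acid cleavage of a tert-butyl ester, no carbocation is formed that could alkylate the electron-rich ring.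

Step 4
Reactants: 6 3,3-bis(methoxycarbonyl)-3-(2,3,4-trimethoxyphenyl)propanoic acid
Product: 7 dimethyl 5,6,7-trimethoxy-3-oxoindane-1,1-dicarboxylate
Conditions: P2O5/MeSO3H (Eaton's reagent), 50 °C, high dilution
Reagents that add atoms: none
Why: Intramolecular Friedel–Crafts acylation through the acylium ion of 6; only C6 of the aryl group can be reached in a five-membered transition state, it is para to the 3-methoxy group, and the geminal esters favour closure (Thorpe–Ingold effect). A protic dehydrating acid is preferred to AlCl3, which could demethylate the 2-methoxy group and lead to a lactone, and dilution suppresses intermolecular acylation at the more electron-rich C5.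

Step 5
Reactants: 7 dimethyl 5,6,7-trimethoxy-3-oxoindane-1,1-dicarboxylate; 8 2-butyne
Product: 11 dimethyl 2,3,4-trimethoxy-7,8-dimethyl-9-oxo-6,9-dihydro-5H-benzo[7]annulene-5,5-dicarboxylate, via indanone ketimine 9 (not isolated), via ring-expanded ketimine 10 (not isolated)
Conditions: [Rh(C2H4)2Cl]2 (5 mol%), IMes (10 mol%), 2-amino-3-picoline (50 mol%), TsOH·H2O (10 mol%), 2-butyne (5 equiv), 1,4-dioxane, 130 °C, sealed tube
Reagents that add atoms: none
Why: 2-Amino-3-picoline condenses with the C3 ketone of 7 to ketimine 9, whose pyridine nitrogen holds monovalent rhodium next to the C3–C2 bond. Oxidative addition of this C(=N)–CH2 bond gives a six-membered trivalent rhodacycle that has no β-hydrogen, because the next carbon is the quaternary diester carbon. 2-Butyne inserts into a Rh–C bond and C–C reductive elimination makes the second bond, so that C9–C8 and C7–C6 are formed and ketimine 10 results; the water from the condensation hydrolyses 10 to 11 and returns the amine. The closest known reaction type is the rhodium–N-heterocyclic-carbene-catalysed two-carbon ring expansion of 1-indanones with ethylene or internal alkynes under a transient 2-aminopyridine directing group. Ring B is closed by reductive elimination from an eight-membered rhodacycle, that is by ring expansion of the five-membered ketone and not by an exo or endo cyclisation of a chain. No stereocentre is created. The step needs site selectivity between the C(=O)–CH2 and the C(=O)–aryl bond; it is secured by the ketimine geometry, in which the pyridyl group lies on the CH2 side, away from the peri C4–H, and by the 3-methyl group, which turns the pyridine nitrogen towards that bond. Regioselectivity of insertion is not needed because 8 is symmetric, and the strongly donating IMes ligand favours C–C oxidative addition over alkyne oligomerisation.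

Step 6
Reactants: 11 dimethyl 2,3,4-trimethoxy-7,8-dimethyl-9-oxo-6,9-dihydro-5H-benzo[7]annulene-5,5-dicarboxylate
Product: 13 dimethyl (7R,8S)-2,3,4-trimethoxy-7,8-dimethyl-9-oxo-6,7,8,9-tetrahydro-5H-benzo[7]annulene-5,5-dicarboxylate, via cis-ketone 12 (not isolated)
Conditions: H2 (50 bar), [Ir(cod)(iPr-PHOX)][B(C6H3(CF3)2)4] (2 mol%, the enantiomer that leads to the 7R series), CH2Cl2, 23 °C; then NaOMe (20 mol%), MeOH, 23 °C
Reagents that add atoms: none
Why: Proposed new method: a cationic iridium–phosphinooxazoline dihydride should bind the C7=C8 bond (the C9 carbonyl can serve as a second donor) and, by migratory insertion and reductive elimination, add both hydrogen atoms syn to the Si face of C7 and C8 that the ligand leaves open, which sets 7R and gives the cis ketone 12 (8R); the closest known reaction types are the iridium–N,P-catalysed asymmetric hydrogenation of trisubstituted α,β-unsaturated ketones and of unfunctionalised tetrasubstituted cyclic alkenes, and a CuH–phosphine catalyst was not chosen because it reduces aryl ketones and α-substituted enones at the carbonyl group. Methoxide then enolises the ketone and equilibrates C8 to the trans isomer 13 (8S), in which both methyl groups can be pseudo-equatorial, while C7 has no acidic hydrogen and keeps its configuration.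

Step 7
Reactants: 13 dimethyl (7R,8S)-2,3,4-trimethoxy-7,8-dimethyl-9-oxo-6,7,8,9-tetrahydro-5H-benzo[7]annulene-5,5-dicarboxylate
Product: 14 dimethyl (7R,8S,9R)-9-hydroxy-2,3,4-trimethoxy-7,8-dimethyl-6,7,8,9-tetrahydro-5H-benzo[7]annulene-5,5-dicarboxylate
Conditions: (S)-2-methyl-CBS-oxazaborolidine (20 mol%), BH3·SMe2, THF, −20 °C; MeOH quench
Reagents that add atoms: none
Why: Corey–Bakshi–Shibata reduction: the ketone binds the catalyst boron through the lone pair on the C8 side (the fused arene with its in-plane peri C1–H acts as the large group) and hydride passes from the nitrogen-bound borane to the Si face of C9, which sets 9R, the sense known for 1-tetralone-type ketones. The esters are not reduced by BH3 at this temperature and C8 is not epimerised under the non-basic conditions.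

Step 8
Reactants: 14 dimethyl (7R,8S,9R)-9-hydroxy-2,3,4-trimethoxy-7,8-dimethyl-6,7,8,9-tetrahydro-5H-benzo[7]annulene-5,5-dicarboxylate
Product: 15 dimethyl (7R,8S,9R)-9-[(tert-butyldimethylsilyl)oxy]-2,3,4-trimethoxy-7,8-dimethyl-6,7,8,9-tetrahydro-5H-benzo[7]annulene-5,5-dicarboxylate
Conditions: TBSOTf, 2,6-lutidine, CH2Cl2, 0 °C
Reagents that add atoms: tert-butyldimethylsilyl trifluoromethanesulfonate, CC(C)(C)[Si](C)(C)OS(=O)(=O)C(F)(F)F
Why: Silylation of a hindered benzylic secondary alcohol with the reactive silyl triflate under a hindered pyridine base, with retention at C9. The ether masks the C9 oxygen against LiAlH4, the Swern reagent and DBU and can be removed by fluoride without acid.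

Step 9
Reactants: 15 dimethyl (7R,8S,9R)-9-[(tert-butyldimethylsilyl)oxy]-2,3,4-trimethoxy-7,8-dimethyl-6,7,8,9-tetrahydro-5H-benzo[7]annulene-5,5-dicarboxylate
Product: 16 [(7R,8S,9R)-9-[(tert-butyldimethylsilyl)oxy]-2,3,4-trimethoxy-7,8-dimethyl-6,7,8,9-tetrahydro-5H-benzo[7]annulene-5,5-diyl]dimethanol
Conditions: LiAlH4, THF, 0 → 23 °C
Reagents that add atoms: none
Why: Hydride reduction of both esters to the 2,2-disubstituted propane-1,3-diol; the silyl ether, the aryl ethers and the three stereocentres are inert to LiAlH4.

Step 10
Reactants: 16 [(7R,8S,9R)-9-[(tert-butyldimethylsilyl)oxy]-2,3,4-trimethoxy-7,8-dimethyl-6,7,8,9-tetrahydro-5H-benzo[7]annulene-5,5-diyl]dimethanol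
Product: 17 (7R,8S,9R)-9-[(tert-butyldimethylsilyl)oxy]-2,3,4-trimethoxy-7,8-dimethyl-6,7,8,9-tetrahydro-5H-benzo[7]annulene-5,5-dicarbaldehyde
Conditions: (COCl)2, DMSO, CH2Cl2, −78 °C; Et3N, −78 → 0 °C
Reagents that add atoms: none
Why: Swern oxidation: both primary alcohols are converted into alkoxysulfonium ions before the base is added, so no hydroxy aldehyde capable of retro-aldol loss of formaldehyde is exposed to base. 17 has no α-hydrogen, cannot enolise, and is taken on without chromatography.

Step 11
Reactants: 17 (7R,8S,9R)-9-[(tert-butyldimethylsilyl)oxy]-2,3,4-trimethoxy-7,8-dimethyl-6,7,8,9-tetrahydro-5H-benzo[7]annulene-5,5-dicarbaldehyde; 18 1,3-dimethoxypropan-2-one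
Product: 20 (7R,8S,9R)-9-[(tert-butyldimethylsilyl)oxy]-2,3,3',4,5'-pentamethoxy-7,8-dimethyl-6,7,8,9-tetrahydrospiro[benzo[7]annulene-5,1'-cyclohexa[2,5]dien]-4'-one, via cyclic bis-aldol 19 (not isolated)
Conditions: DBU, 4 Å molecular sieves, MeCN, 0 → 60 °C
Reagents that add atoms: none
Why: Twofold aldol condensation of a non-enolisable dialdehyde with a ketone that has two α-methylene groups (Claisen–Schmidt type): intermolecular aldol addition, 6-(enolendo)-exo-trig aldol ring closure to 19 and two E1cB dehydrations, driven by the cross-conjugated dienone. The ring must close before the first dehydration, since an acyclic enone would form with C5 trans to the carbonyl group; a non-nucleophilic amidine base in a dry aprotic solvent is chosen so that no hydroxide or alkoxide is present to remove a formyl group from 17 by retro-Claisen cleavage. C5 becomes the symmetric spiro atom and C7, C8 and C9 are not touched.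

Step 12
Reactants: 20 (7R,8S,9R)-9-[(tert-butyldimethylsilyl)oxy]-2,3,3',4,5'-pentamethoxy-7,8-dimethyl-6,7,8,9-tetrahydrospiro[benzo[7]annulene-5,1'-cyclohexa[2,5]dien]-4'-one
Product: 21 (7R,8S,9R)-9-hydroxy-2,3,3',4,5'-pentamethoxy-7,8-dimethyl-6,7,8,9-tetrahydrospiro[benzo[7]annulene-5,1'-cyclohexa[2,5]dien]-4'-one
Conditions: Bu4NF, AcOH, THF, 0 → 23 °C
Reagents that add atoms: none
Why: Fluoride cleaves the Si–O bond (strong Si–F bond) with retention at C9. Acetic acid buffers the alkoxide, so the dienone meets neither strong base nor strong acid, which would cause conjugate addition, dienone–phenol rearrangement or ionisation at C9.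

Step 13
Reactants: 21 (7R,8S,9R)-9-hydroxy-2,3,3',4,5'-pentamethoxy-7,8-dimethyl-6,7,8,9-tetrahydrospiro[benzo[7]annulene-5,1'-cyclohexa[2,5]dien]-4'-one
Product: 22 (7R,8S,9R)-2,3,3',4,5'-pentamethoxy-7,8-dimethyl-4'-oxo-6,7,8,9-tetrahydrospiro[benzo[7]annulene-5,1'-cyclohexa[2,5]dien]-9-yl acetate
Conditions: Ac2O, pyridine, DMAP (cat.), CH2Cl2, 23 °C
Reagents that add atoms: acetic anhydride, CC(=O)OC(C)=O
Why: DMAP-catalysed acylation of the secondary alcohol at oxygen, with retention at C9; the mildly basic medium leaves the dienone intact.

## Compound list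

1 | 1-bromo-2,3,4-trimethoxybenzene | COc1ccc(Br)c(OC)c1OC | starting material
2 | dimethyl malonate | COC(=O)CC(=O)OC | starting material
3 | dimethyl 2-(2,3,4-trimethoxyphenyl)malonate | COC(=O)C(C(=O)OC)c1ccc(OC)c(OC)c1OC | intermediate
4 | benzyl bromoacetate | BrCC(=O)OCc1ccccc1 | starting material
5 | 2-benzyl 1,1-dimethyl 1-(2,3,4-trimethoxyphenyl)ethane-1,1,2-tricarboxylate | COC(=O)C(CC(=O)OCc1ccccc1)(C(=O)OC)c1ccc(OC)c(OC)c1OC | intermediate
6 | 3,3-bis(methoxycarbonyl)-3-(2,3,4-trimethoxyphenyl)propanoic acid | COC(=O)C(CC(=O)O)(C(=O)OC)c1ccc(OC)c(OC)c1OC | intermediate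
7 | dimethyl 5,6,7-trimethoxy-3-oxoindane-1,1-dicarboxylate | COC(=O)C1(C(=O)OC)CC(=O)c2cc(OC)c(OC)c(OC)c21 | intermediate
8 | 2-butyne | CC#CC | starting material
9 | indanone ketimine, dimethyl 5,6,7-trimethoxy-3-[(3-methylpyridin-2-yl)imino]indane-1,1-dicarboxylate (not isolated) | COC(=O)C1(C(=O)OC)CC(=Nc3ncccc3C)c2cc(OC)c(OC)c(OC)c21 | intermediate
10 | ring-expanded ketimine, dimethyl 2,3,4-trimethoxy-7,8-dimethyl-9-[(3-methylpyridin-2-yl)imino]-6,9-dihydro-5H-benzo[7]annulene-5,5-dicarboxylate (not isolated) | COC(=O)C1(C(=O)OC)CC(C)=C(C)C(=Nc3ncccc3C)c2cc(OC)c(OC)c(OC)c21 | intermediate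
11 | dimethyl 2,3,4-trimethoxy-7,8-dimethyl-9-oxo-6,9-dihydro-5H-benzo[7]annulene-5,5-dicarboxylate | COC(=O)C1(C(=O)OC)CC(C)=C(C)C(=O)c2cc(OC)c(OC)c(OC)c21 | intermediate
12 | cis-ketone, dimethyl (7R,8R)-2,3,4-trimethoxy-7,8-dimethyl-9-oxo-6,7,8,9-tetrahydro-5H-benzo[7]annulene-5,5-dicarboxylate (not isolated) | COC(=O)C1(C(=O)OC)C[C@@H](C)[C@@H](C)C(=O)c2cc(OC)c(OC)c(OC)c21 | intermediate
13 | dimethyl (7R,8S)-2,3,4-trimethoxy-7,8-dimethyl-9-oxo-6,7,8,9-tetrahydro-5H-benzo[7]annulene-5,5-dicarboxylate (methyl groups trans) | COC(=O)C1(C(=O)OC)C[C@@H](C)[C@H](C)C(=O)c2cc(OC)c(OC)c(OC)c21 | intermediate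
14 | dimethyl (7R,8S,9R)-9-hydroxy-2,3,4-trimethoxy-7,8-dimethyl-6,7,8,9-tetrahydro-5H-benzo[7]annulene-5,5-dicarboxylate | COC(=O)C1(C(=O)OC)C[C@@H](C)[C@H](C)[C@@H](O)c2cc(OC)c(OC)c(OC)c21 | intermediate
15 | dimethyl (7R,8S,9R)-9-[(tert-butyldimethylsilyl)oxy]-2,3,4-trimethoxy-7,8-dimethyl-6,7,8,9-tetrahydro-5H-benzo[7]annulene-5,5-dicarboxylate | COC(=O)C1(C(=O)OC)C[C@@H](C)[C@H](C)[C@@H](O[Si](C)(C)C(C)(C)C)c2cc(OC)c(OC)c(OC)c21 | intermediate
16 | [(7R,8S,9R)-9-[(tert-butyldimethylsilyl)oxy]-2,3,4-trimethoxy-7,8-dimethyl-6,7,8,9-tetrahydro-5H-benzo[7]annulene-5,5-diyl]dimethanol | OCC1(CO)C[C@@H](C)[C@H](C)[C@@H](O[Si](C)(C)C(C)(C)C)c2cc(OC)c(OC)c(OC)c21 | intermediate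
17 | (7R,8S,9R)-9-[(tert-butyldimethylsilyl)oxy]-2,3,4-trimethoxy-7,8-dimethyl-6,7,8,9-tetrahydro-5H-benzo[7]annulene-5,5-dicarbaldehyde | O=CC1(C=O)C[C@@H](C)[C@H](C)[C@@H](O[Si](C)(C)C(C)(C)C)c2cc(OC)c(OC)c(OC)c21 | intermediate
18 | 1,3-dimethoxypropan-2-one | COCC(=O)COC | starting material
19 | cyclic bis-aldol, (7R,8S,9R)-9-[(tert-butyldimethylsilyl)oxy]-2',6'-dihydroxy-2,3,3',4,5'-pentamethoxy-7,8-dimethyl-6,7,8,9-tetrahydrospiro[benzo[7]annulene-5,1'-cyclohexan]-4'-one, mixture of diastereomers at C2', C3', C5' and C6' (not isolated) | COC1C(O)C2(C(O)C(OC)C1=O)C[C@@H](C)[C@H](C)[C@@H](O[Si](C)(C)C(C)(C)C)c1cc(OC)c(OC)c(OC)c12 | intermediate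
20 | (7R,8S,9R)-9-[(tert-butyldimethylsilyl)oxy]-2,3,3',4,5'-pentamethoxy-7,8-dimethyl-6,7,8,9-tetrahydrospiro[benzo[7]annulene-5,1'-cyclohexa[2,5]dien]-4'-one | COC1=CC2(C=C(OC)C1=O)C[C@@H](C)[C@H](C)[C@@H](O[Si](C)(C)C(C)(C)C)c1cc(OC)c(OC)c(OC)c12 | intermediate
21 | (7R,8S,9R)-9-hydroxy-2,3,3',4,5'-pentamethoxy-7,8-dimethyl-6,7,8,9-tetrahydrospiro[benzo[7]annulene-5,1'-cyclohexa[2,5]dien]-4'-one | COC1=CC2(C=C(OC)C1=O)C[C@@H](C)[C@H](C)[C@@H](O)c1cc(OC)c(OC)c(OC)c12 | intermediate
22 | (7R,8S,9R)-2,3,3',4,5'-pentamethoxy-7,8-dimethyl-4'-oxo-6,7,8,9-tetrahydrospiro[benzo[7]annulene-5,1'-cyclohexa[2,5]dien]-9-yl acetate | COC1=CC2(C=C(OC)C1=O)C[C@@H](C)[C@H](C)[C@@H](OC(C)=O)c1cc(OC)c(OC)c(OC)c12 | target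

## Step count and least certain steps

Total step count: 13. Longest linear sequence: 13 steps (1 to 22); 2, 4, 8 and 18 enter as purchased reagents.

**Step 6 (Proposed new method).** The catalyst may fail to turn over on the hindered, electron-poor tetrasubstituted alkene, or may discriminate poorly between its two faces. The fallback uses known chemistry, sets out from 11 and returns at 14:
- Radical conjugate reduction by hydrogen-atom transfer (Mn(dpm)3 cat., PhSiH3, iPrOH, 23 °C) followed by NaOMe in MeOH should give the racemic trans-ketone F1.
- Reduction under the conditions of step 7, where the reagent controls C9, converts the two enantiomers into diastereomers: 14 and the (7S,8R,9R)-hydroxy diester F2.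
- The two are separated by chromatography. The price is that at most half of the material is carried forward.

**Step 5 (key step).** Oxidative addition into a C–C bond whose methylene is flanked by a quaternary carbon may be slow, and the esters may hold the metal; ester aminolysis by the directing amine and alkyne oligomerisation could then take over at 130 °C. The fallback builds ring B by a classical acylation, sets out from 3 and returns at 11:
- Purchased 2,3-dimethylmaleic anhydride is reduced (NaBH4) to 3,4-dimethylfuran-2(5H)-one F3.
- F3 is opened with Me3SiBr and benzyl alcohol to benzyl (2Z)-4-bromo-2,3-dimethylbut-2-enoate F4.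
- The sodium enolate of 3 is alkylated with F4 to the malonate triester F5.
- Hydrogenolysis (H2, Pd/C) frees the (2Z)-pentenoic acid F6.
- Friedel–Crafts closure of the seven-membered ring (P2O5/MeSO3H) gives 11.

**Step 11.** A formyl group may be lost from 17 by retro-Claisen cleavage before the first aldol addition, or the sequence may stall before the second dehydration. The fallback turns this weakness into the route, sets out from 17 and returns at 20:
- K2CO3 in MeOH deliberately removes one formyl group and gives the mono-aldehyde F7 (C5 epimers).
- F7 with DBU and 1,3,4-trimethoxybut-3-en-2-one F8 (from 18 by formylation and O-methylation) undergoes conjugate addition–elimination at the β-carbon and intramolecular aldol condensation to 20.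

**Step 7.** Facial selectivity may be eroded, because the α-branch at C8 reduces the size difference between the two ketone substituents or because the substrate bias opposes the catalyst. The fallback uses substrate control and inversion, sets out from 13 and returns at 14:
- Li[(sBu)3BH] in THF at −78 °C should deliver hydride anti to the C8 methyl group and give the (9S)-alcohol F9.
- Mitsunobu reaction (4-nitrobenzoic acid, PPh3, DIAD) inverts C9 to the (9R)-4-nitrobenzoate F10.
- K2CO3 in MeOH releases 14.

## Further compounds

F1 | step 6 | racemic trans-ketone, dimethyl (7R,8S)- and (7S,8R)-2,3,4-trimethoxy-7,8-dimethyl-9-oxo-6,7,8,9-tetrahydro-5H-benzo[7]annulene-5,5-dicarboxylate (both enantiomers written) | COC(=O)C1(C(=O)OC)C[C@@H](C)[C@H](C)C(=O)c2cc(OC)c(OC)c(OC)c21.COC(=O)C1(C(=O)OC)C[C@H](C)[C@@H](C)C(=O)c2cc(OC)c(OC)c(OC)c21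
F2 | step 6 | dimethyl (7S,8R,9R)-9-hydroxy-2,3,4-trimethoxy-7,8-dimethyl-6,7,8,9-tetrahydro-5H-benzo[7]annulene-5,5-dicarboxylate | COC(=O)C1(C(=O)OC)C[C@H](C)[C@@H](C)[C@@H](O)c2cc(OC)c(OC)c(OC)c21
F3 | step 5 | 3,4-dimethylfuran-2(5H)-one | CC1=C(C)C(=O)OC1
F4 | step 5 | benzyl (2Z)-4-bromo-2,3-dimethylbut-2-enoate | BrC/C(C)=C(/C)C(=O)OCc1ccccc1
F5 | step 5 | dimethyl 2-[(2Z)-4-(benzyloxy)-2,3-dimethyl-4-oxobut-2-en-1-yl]-2-(2,3,4-trimethoxyphenyl)malonate | COC(=O)C(C/C(C)=C(/C)C(=O)OCc1ccccc1)(C(=O)OC)c1ccc(OC)c(OC)c1OC
F6 | step 5 | (2Z)-5,5-bis(methoxycarbonyl)-2,3-dimethyl-5-(2,3,4-trimethoxyphenyl)pent-2-enoic acid | COC(=O)C(C/C(C)=C(/C)C(=O)O)(C(=O)OC)c1ccc(OC)c(OC)c1OC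
F7 | step 11 | (7R,8S,9R)-9-[(tert-butyldimethylsilyl)oxy]-2,3,4-trimethoxy-7,8-dimethyl-6,7,8,9-tetrahydro-5H-benzo[7]annulene-5-carbaldehyde (C5 epimers) | O=CC1C[C@@H](C)[C@H](C)[C@@H](O[Si](C)(C)C(C)(C)C)c2cc(OC)c(OC)c(OC)c21
F8 | step 11 | 1,3,4-trimethoxybut-3-en-2-one | COC=C(OC)C(=O)COC
F9 | step 7 | dimethyl (7R,8S,9S)-9-hydroxy-2,3,4-trimethoxy-7,8-dimethyl-6,7,8,9-tetrahydro-5H-benzo[7]annulene-5,5-dicarboxylate | COC(=O)C1(C(=O)OC)C[C@@H](C)[C@H](C)[C@H](O)c2cc(OC)c(OC)c(OC)c21
F10 | step 7 | dimethyl (7R,8S,9R)-2,3,4-trimethoxy-7,8-dimethyl-9-[(4-nitrobenzoyl)oxy]-6,7,8,9-tetrahydro-5H-benzo[7]annulene-5,5-dicarboxylate | COC(=O)C1(C(=O)OC)C[C@@H](C)[C@H](C)[C@@H](OC(=O)c3ccc(cc3)[N+](=O)[O-])c2cc(OC)c(OC)c(OC)c21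
A1 | alternative 1 | 9-deacetoxy target, 2,3,3',4,5'-pentamethoxy-7,8-dimethyl-6,7,8,9-tetrahydrospiro[benzo[7]annulene-5,1'-cyclohexa[2,5]dien]-4'-one with trans methyl groups (7R,8R by the sequence rule, same spatial arrangement as the target) | COC1=CC2(C=C(OC)C1=O)C[C@@H](C)[C@H](C)Cc1cc(OC)c(OC)c(OC)c12
A2 | alternative 1 | 2,3,4-trimethoxy-7,8-dimethyl-6,7,8,9-tetrahydro-5H-benzo[7]annulene-5-carbaldehyde with trans methyl groups (C5 epimers) | O=CC1C[C@@H](C)[C@H](C)Cc2cc(OC)c(OC)c(OC)c21
A3 | alternative 1 | 1,3,4-trimethoxybut-3-en-2-one | COC=C(OC)C(=O)COC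
A4 | alternative 2 | C9 tert-butyldimethylsilyl ether of the deacetyl target (identical with 20) | COC1=CC2(C=C(OC)C1=O)C[C@@H](C)[C@H](C)[C@@H](O[Si](C)(C)C(C)(C)C)c1cc(OC)c(OC)c(OC)c12
A5 | alternative 2 | 4-{6-[(1R,2S,3S)-1-[(tert-butyldimethylsilyl)oxy]-4-iodo-2,3-dimethylbutyl]-2,3,4-trimethoxyphenyl}-2,6-dimethoxyphenol | IC[C@@H](C)[C@H](C)[C@@H](O[Si](C)(C)C(C)(C)C)c1cc(OC)c(OC)c(OC)c1-c1cc(OC)c(O)c(OC)c1
A6 | alternative 3 | allyl (7R,8S)-2,3,4-trimethoxy-7,8-dimethyl-5-oxo-6,7,8,9-tetrahydro-5H-benzo[7]annulene-9-carboxylate (C9 epimers) | O=C1C[C@@H](C)[C@H](C)C(C(=O)OCC=C)c2cc(OC)c(OC)c(OC)c21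
A7 | alternative 3 | 3,4,5-trimethoxy-2-(trimethylsilyl)phenyl trifluoromethanesulfonate | COc1cc(OS(=O)(=O)C(F)(F)F)c([Si](C)(C)C)c(OC)c1OC
A8 | alternative 3 | 3,4,5-trimethoxybenzyne (1,2-didehydro-3,4,5-trimethoxybenzene) | COC1=C(OC)C(OC)=CC#C1
A9 | alternative 3 | allyl (2S,3R)-2,3-dimethyl-5-oxocyclopentane-1-carboxylate (C1 epimers) | O=C1C[C@@H](C)[C@H](C)C1C(=O)OCC=C
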